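**Strategy.** The 2-aryl-3-hydroxymethyl-2,3-dihydrobenzofuran is read as a ring-contracted flavanone: the CH2OH carbon, C3, C2 and the O1–C7a aryl ether are C4, C3, C2 and O1–C8a of a 2-arylchroman-4-one. An enantiopure (2R)-flavanone, carrying a C6 bromine for the later stilbene and the ring B phenol as its acetate, is made by asymmetric arylation of a chromone. Trivalent iodine in trimethyl orthoformate then moves the fused aryl carbon C4a from C4 to C3 in one operation: the C3–C3a bond forms, the pyranone shrinks to the dihydrofuran, C3 is set trans to the C2 aryl group and C4 is left outside the ring as a methyl ester. Reduction, Heck coupling and deacetylation complete the target.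

Key step: step 5

Assumption: (S)-t-BuPyOx is taken to deliver the aryl group to the chromone face that leads to the (2R)-flavanone, by analogy with its sense on cyclic enones; if the sense proved opposite, (R)-t-BuPyOx would be used with no other change.

Descriptor note: C3 is R in ester 10 and S in 11, 15 and 16 only because the CIP ranking of its substituents changes on reduction of the ester; the spatial arrangement (trans) is the same. The acetate of 7 is kept through the key step on purpose, and the boron partner is acetylated before any oxidant is used.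

**Step 1**
Reactants: 1 1-(5-bromo-2-hydroxy-3-methoxyphenyl)ethanone
Product: 3 6-bromo-8-methoxy-4H-chromen-4-one, via enaminone 2 (not isolated)
Conditions: Me2NCH(OMe)2, toluene, 100 °C; evaporate; then conc. HCl, CH2Cl2, 40 °C
Reagents that add atoms: N,N-dimethylformamide dimethyl acetal, COC(OC)N(C)C
Why: Condensation of the methyl ketone with the formamide acetal gives enaminone 2, and acid then triggers intramolecular conjugate addition of the phenol and loss of dimethylamine (the enaminone route to chromones), which closes the pyranone without touching the aryl bromide.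

**Step 2**
Reactants: 4 2,6-dimethoxy-4-(4,4,5,5-tetramethyl-1,3,2-dioxaborolan-2-yl)phenol
Product: 5 2,6-dimethoxy-4-(4,4,5,5-tetramethyl-1,3,2-dioxaborolan-2-yl)phenyl acetate
Conditions: Ac2O, pyridine, DMAP (cat.), CH2Cl2, rt
Reagents that add atoms: acetic anhydride, CC(=O)OC(C)=O
Why: DMAP-catalysed O-acetylation of the hindered phenol is routine, and it is done first because the free syringol-type phenol would not survive the periodate of step 3 or the oxidant of step 5.

**Step 3**
Reactants: 5 2,6-dimethoxy-4-(4,4,5,5-tetramethyl-1,3,2-dioxaborolan-2-yl)phenyl acetate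
Product: 6 (4-acetoxy-3,5-dimethoxyphenyl)boronic acid
Conditions: NaIO4, THF/H2O, rt; then 1 M HCl, rt
Reagents that add atoms: water, O
Why: Periodate cleaves the pinacol released in the hydrolysis equilibrium of the boronate (Malaprade glycol cleavage), which drives the ester to the free boronic acid needed for transmetalation in step 4, and the aryl acetate should tolerate cold dilute acid (ammonium acetate is avoided because it can cleave aryl acetates).

**Step 4**
Reactants: 3 6-bromo-8-methoxy-4H-chromen-4-one; 6 (4-acetoxy-3,5-dimethoxyphenyl)boronic acid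
Product: 7 (2R)-2-(4-acetoxy-3,5-dimethoxyphenyl)-6-bromo-8-methoxychroman-4-one
Conditions: Pd(OCOCF3)2 (5 mol%), (S)-t-BuPyOx (6 mol%), NH4PF6 (30 mol%), H2O (5 equiv), ClCH2CH2Cl, 60 °C; recrystallise
Reagents that add atoms: none
Why: Asymmetric conjugate addition of an arylboronic acid to a chromone under cationic divalent-palladium pyridine-oxazoline catalysis, in which the aryl–palladium species adds across C2=C3 from the face left open by the tert-butyl group of the ligand and so sets C2 as R, water protonates the palladium enolate, and the aryl bromide and the acetate stay untouched because palladium remains divalent throughout.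

**Step 5**
Reactants: 7 (2R)-2-(4-acetoxy-3,5-dimethoxyphenyl)-6-bromo-8-methoxychroman-4-one
Product: 10 methyl (2R,3R)-2-(4-acetoxy-3,5-dimethoxyphenyl)-5-bromo-7-methoxy-2,3-dihydro-1-benzofuran-3-carboxylate, via enol ether 8 (not isolated), via iodanyl ketal 9 (not isolated)
Conditions: PhI(OAc)2 (1.3 equiv), conc. H2SO4, HC(OMe)3, 0 °C to rt; then aq. NaHCO3
Reagents that add atoms: trimethyl orthoformate, COC(OC)OC
Why: Acid and the orthoformate convert ketone 7 into enol ether 8, electrophilic trivalent iodine adds to C3 on the face opposite the C2 aryl group while methanol adds to C4 to give iodanyl ketal 9, and the C4–C4a bond, antiperiplanar to the C3–I bond, then shifts to C3 as iodobenzene departs, so that old C4, now exocyclic and carrying two methoxy groups, ends as the methyl ester after loss of one methyl group. The closest known reaction type is the oxidative rearrangement of aryl ketones to arylalkanoic esters by hypervalent iodine or Tl(NO3)3 in trimethyl orthoformate, which is established for flavanones as a route to trans methyl 2-aryl-2,3-dihydrobenzofuran-3-carboxylates. The five-membered ring is not closed by a cyclisation but arises from the pyranone by the 1,2-shift, so no ring-closure mode applies. The new stereocentre C3 is controlled by the existing C2 centre, since iodination anti to the aryl group followed by migration with inversion at C3 places the ester trans to the aryl group, and the trans ester is also the more stable epimer. The step needs migration of ring A to win over dehydrogenation to the flavone and over a shift of the C2 aryl group, and it needs C2 to stay intact; the ring oxygen O1 ortho to C4a makes that carbon a good migrating group, while the acetate keeps ring B electron-poor enough to slow both its own migration and acid ionisation of the benzylic C2–O1 bond.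

**Step 6**
Reactants: 10 methyl (2R,3R)-2-(4-acetoxy-3,5-dimethoxyphenyl)-5-bromo-7-methoxy-2,3-dihydro-1-benzofuran-3-carboxylate
Product: 11 4-[(2R,3S)-5-bromo-3-(hydroxymethyl)-7-methoxy-2,3-dihydro-1-benzofuran-2-yl]-2,6-dimethoxyphenol
Conditions: LiBH4, THF, 0 °C to rt; then aq. NH4Cl
Reagents that add atoms: none
Why: Hydride reduction of the methyl ester to the primary alcohol with LiBH4 should also cleave the aryl acetate (any that survives is removed in step 8), should leave the aryl bromide and both stereocentres alone, and is placed before the coupling so that the base-sensitive β-aryloxy ester never meets hot amine.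

**Step 7**
Reactants: 12 3,5-dihydroxybenzaldehyde
Product: 14 3,5-diacetoxystyrene, via 3,5-dihydroxystyrene 13 (not isolated)
Conditions: Ph3PCH3Br, KOtBu (excess), THF, 0 °C to rt; then Ac2O, 0 °C to rt (same flask)
Reagents that add atoms: methyltriphenylphosphonium bromide, C[P+](c1ccccc1)(c1ccccc1)c1ccccc1.[Br-]; acetic anhydride, CC(=O)OC(C)=O
Why: Wittig methylenation with excess base and ylide (two equivalents of base are taken up by the phenols) gives the polymerisation-prone dihydroxystyrene 13, which is acetylated in the same flask so that only the stable diacetate is handled.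

**Step 8**
Reactants: 11 4-[(2R,3S)-5-bromo-3-(hydroxymethyl)-7-methoxy-2,3-dihydro-1-benzofuran-2-yl]-2,6-dimethoxyphenol; 14 3,5-diacetoxystyrene
Product: 16 gnetucleistol F, via stilbene diacetate 15 (not isolated)
Conditions: Pd(OAc)2, P(o-tol)3, Et3N, DMF, 100 °C, argon; then K2CO3, MeOH, rt; aq. NH4Cl
Reagents that add atoms: none
Why: Mizoroki–Heck coupling of the aryl bromide with the terminal styrene should place the aryl group on the unsubstituted alkene carbon and give the E-stilbene by syn β-hydride elimination, after which carbonate-mediated methanolysis (transesterification) removes all acetates, including any scrambled onto other hydroxyl groups, without affecting the two stereocentres.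

**Compound list**
1 | 1-(5-bromo-2-hydroxy-3-methoxyphenyl)ethanone | CC(=O)c1cc(Br)cc(OC)c1O | starting material
2 | (E)-1-(5-bromo-2-hydroxy-3-methoxyphenyl)-3-(dimethylamino)prop-2-en-1-one | CN(C)/C=C/C(=O)c1cc(Br)cc(OC)c1O | intermediate (not isolated)
3 | 6-bromo-8-methoxy-4H-chromen-4-one | O=c1ccoc2c(OC)cc(Br)cc12 | intermediate
4 | 2,6-dimethoxy-4-(4,4,5,5-tetramethyl-1,3,2-dioxaborolan-2-yl)phenol | COc1cc(B2OC(C)(C)C(C)(C)O2)cc(OC)c1O | starting material
5 | 2,6-dimethoxy-4-(4,4,5,5-tetramethyl-1,3,2-dioxaborolan-2-yl)phenyl acetate | COc1cc(B2OC(C)(C)C(C)(C)O2)cc(OC)c1OC(C)=O | intermediate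
6 | (4-acetoxy-3,5-dimethoxyphenyl)boronic acid | COc1cc(B(O)O)cc(OC)c1OC(C)=O | intermediate
7 | (2R)-2-(4-acetoxy-3,5-dimethoxyphenyl)-6-bromo-8-methoxychroman-4-one | COc1cc([C@H]2CC(=O)c3cc(Br)cc(OC)c3O2)cc(OC)c1OC(C)=O | intermediate
8 | (2R)-2-(4-acetoxy-3,5-dimethoxyphenyl)-6-bromo-4,8-dimethoxy-2H-chromene | COc1cc([C@H]2C=C(OC)c3cc(Br)cc(OC)c3O2)cc(OC)c1OC(C)=O | intermediate (not isolated)
9 | 4-[(2S,3S)-3-[acetoxy(phenyl)-λ3-iodanyl]-6-bromo-4,4,8-trimethoxychroman-2-yl]-2,6-dimethoxyphenyl acetate, iodine trans to the C2 aryl group, drawn with acetate as the second ligand on iodine | COc1cc([C@H]2[C@H](I(OC(C)=O)c4ccccc4)C(OC)(OC)c3cc(Br)cc(OC)c3O2)cc(OC)c1OC(C)=O | intermediate (not isolated)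
10 | methyl (2R,3R)-2-(4-acetoxy-3,5-dimethoxyphenyl)-5-bromo-7-methoxy-2,3-dihydro-1-benzofuran-3-carboxylate (trans) | COc1cc([C@@H]2Oc3c(OC)cc(Br)cc3[C@H]2C(=O)OC)cc(OC)c1OC(C)=O | intermediate
11 | 4-[(2R,3S)-5-bromo-3-(hydroxymethyl)-7-methoxy-2,3-dihydro-1-benzofuran-2-yl]-2,6-dimethoxyphenol (trans) | COc1cc([C@@H]2Oc3c(OC)cc(Br)cc3[C@H]2CO)cc(OC)c1O | intermediate
12 | 3,5-dihydroxybenzaldehyde | O=Cc1cc(O)cc(O)c1 | starting material
13 | 3,5-dihydroxystyrene (5-vinylbenzene-1,3-diol) | C=Cc1cc(O)cc(O)c1 | intermediate (not isolated)
14 | 3,5-diacetoxystyrene (5-vinyl-1,3-phenylene diacetate) | C=Cc1cc(OC(C)=O)cc(OC(C)=O)c1 | intermediate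
15 | 5-[(E)-2-[(2R,3S)-2-(4-hydroxy-3,5-dimethoxyphenyl)-3-(hydroxymethyl)-7-methoxy-2,3-dihydro-1-benzofuran-5-yl]vinyl]-1,3-phenylene diacetate | COc1cc([C@@H]2Oc3c(OC)cc(/C=C/c4cc(OC(C)=O)cc(OC(C)=O)c4)cc3[C@H]2CO)cc(OC)c1O | intermediate (not isolated)
16 | gnetucleistol F, 5-[(E)-2-[(2R,3S)-2-(4-hydroxy-3,5-dimethoxyphenyl)-3-(hydroxymethyl)-7-methoxy-2,3-dihydro-1-benzofuran-5-yl]vinyl]benzene-1,3-diol | COc1cc([C@@H]2Oc3c(OC)cc(/C=C/c4cc(O)cc(O)c4)cc3[C@H]2CO)cc(OC)c1O | target

**Step count.** Total: 8 steps. Longest linear sequence: 6 steps (4 → 5 → 6 → 7 → 10 → 11 → 16, steps 2, 3, 4, 5, 6 and 8).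

**Steps most likely to fail**

Step 5 (ring contraction). The iodinated ketal may be diverted into dehydrogenation to the flavone or into migration of the C2 aryl group instead of ring A. The acetate may also be lost by acid methanolysis, after which the freed phenol would be oxidised, and C2 may ionise in the strong acid. Fallback: halogenation and rearrangement are separated, so that no oxidant is present during the aryl shift. Setting out from 7, α-bromination with CuBr2 in EtOAc/CHCl3 at reflux should give trans-(2S,3S)-2-(4-acetoxy-3,5-dimethoxyphenyl)-3,6-dibromo-8-methoxychroman-4-one F1. Ketalisation with HC(OMe)3, MeOH and TsOH would give 4-[(2S,3S)-3,6-dibromo-4,4,8-trimethoxychroman-2-yl]-2,6-dimethoxyphenyl acetate F2. AgBF4 in MeOH then pulls off the C3 bromide and triggers the same C4-to-C3 shift of C4a with inversion, the known silver- or Lewis-acid-assisted 1,2-aryl shift of α-halo ketals to arylalkanoic esters. The route is rejoined at 10.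

Step 4 (asymmetric arylation). Protodeboronation of the electron-rich boronic acid may outrun the addition, and enantioselectivity may be insufficient with the 8-methoxychromone. Fallback: the stereocentre is obtained by resolution instead of asymmetric C–C bond formation. Setting out from 3 and 6, the addition is run with the achiral, more robust Pd(OCOCF3)2/2,2'-bipyridine catalyst to give racemic 2-(4-acetoxy-3,5-dimethoxyphenyl)-6-bromo-8-methoxychroman-4-one F3. Kinetic resolution by asymmetric transfer hydrogenation with RuCl(p-cymene)[(S,S)-TsDPEN] and HCO2H/Et3N in EtOAc should reduce the 2S enantiomer to (2S,4S)-2-(4-acetoxy-3,5-dimethoxyphenyl)-6-bromo-8-methoxychroman-4-ol F4, which is removed by chromatography. The antipodal catalyst is used if the sense is opposite. The unreduced (2R)-ketone is 7, where the route is rejoined.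

Step 8 (Heck coupling). Oxidative addition into the electron-rich bromide may be slow, arylation may occur at the internal alkene carbon, and the styrene may polymerise thermally. The free phenol may also open at C2 through a quinone methide under base at 100 °C. Fallback: the alkene geometry and regiochemistry are fixed in a boron partner and the coupling is run cooler. Setting out from 14, cross-metathesis with vinylboronic acid pinacol ester, using second-generation Grubbs catalyst RuCl2(=CHPh)(H2IMes)(PCy3) in CH2Cl2 at 40 °C, should give 5-[(E)-2-(4,4,5,5-tetramethyl-1,3,2-dioxaborolan-2-yl)vinyl]-1,3-phenylene diacetate F5. Suzuki–Miyaura coupling of F5 with 11 (PdCl2(dppf), K3PO4, dioxane/H2O, 70 °C) would give 15, partly deacetylated. The route is rejoined at 15, which is taken to 16 with K2CO3 in MeOH as in step 8.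

**Further compounds**
F1 | step 5 | (2S,3S)-2-(4-acetoxy-3,5-dimethoxyphenyl)-3,6-dibromo-8-methoxychroman-4-one (3-bromine trans to the aryl group) | COc1cc([C@H]2[C@H](Br)C(=O)c3cc(Br)cc(OC)c3O2)cc(OC)c1OC(C)=O
F2 | step 5 | 4-[(2S,3S)-3,6-dibromo-4,4,8-trimethoxychroman-2-yl]-2,6-dimethoxyphenyl acetate | COc1cc([C@H]2[C@H](Br)C(OC)(OC)c3cc(Br)cc(OC)c3O2)cc(OC)c1OC(C)=O
F3 | step 4 | racemic 2-(4-acetoxy-3,5-dimethoxyphenyl)-6-bromo-8-methoxychroman-4-one | COc1cc(C2CC(=O)c3cc(Br)cc(OC)c3O2)cc(OC)c1OC(C)=O
F4 | step 4 | (2S,4S)-2-(4-acetoxy-3,5-dimethoxyphenyl)-6-bromo-8-methoxychroman-4-ol (cis) | COc1cc([C@@H]2C[C@H](O)c3cc(Br)cc(OC)c3O2)cc(OC)c1OC(C)=O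
F5 | step 8 | 5-[(E)-2-(4,4,5,5-tetramethyl-1,3,2-dioxaborolan-2-yl)vinyl]-1,3-phenylene diacetate | CC(=O)Oc1cc(/C=C/B2OC(C)(C)C(C)(C)O2)cc(OC(C)=O)c1
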